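**Strategy.** With C1 the ester carbon, C2=C3 (methyl on C3), C4, C5, C6 the carbinol, C7 the isopropyl carbon, C8, C9 and C10 the quaternary carbon, the seven-membered ring (C1–C6, C10) holds oxygen on C6 at the centre of C5–C6–C10 and oxygen on C1 at the end of C1–C4. Cutting C4–C5 and C10–C1 therefore gives an oxyallyl cation and a 1-siloxy-3-methylbutadiene. Their (4+3) union delivers the ring, quaternary C10, C1–O, the C2=C3 alkene and the C6 ketone together. The precursor is a tertiary α-chloro methyl ketone whose homoprenyl chain (C7–C9) later closes the five-membered ring. C10 forms racemic; C1 is reset by directed reduction and a camphanate resolution supplies the enantiomer.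

Key step: step 6

Remark on the target: the SMILES corresponds to a cis-fused hydroazulene. C6–OH, C7–isopropyl and C10–CH3 lie on one face (called β), and the C1 ester oxygen lies on the other (α). The descriptors in route numbering are 1R,6S,7R,10R.

Remark on racemates: 3–5, 7 and 11–16 are racemic, and their SMILES show the enantiomer that leads to 21. In 11–14 both C1 epimers are carried together, so C1 is left open in the SMILES.

**Step 1**
Reactants: 1 ethyl 2-methylacetoacetate; 2 5-bromo-2-methylpent-2-ene
Product: 3 ethyl 2-acetyl-2,6-dimethylhept-5-enoate (racemic)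
Conditions: NaH, DMF, 0 °C; then 2, NaI (cat.), 60 °C
Reagents that add atoms: none
Why: Acetoacetic ester alkylation: the sodium enolate of 1 displaces the primary bromide of 2 by SN2 at carbon with iodide catalysis, and the quaternary centre (future C10) may be racemic because it is made planar again in steps 3 and 6.

**Step 2**
Reactants: 3 ethyl 2-acetyl-2,6-dimethylhept-5-enoate
Product: 5 3,7-dimethyloct-6-en-2-one (racemic), via β-keto acid 4 (not isolated)
Conditions: dilute KOH, EtOH/H2O, reflux; then aq. HCl
Reagents that add atoms: none
Why: Ketonic cleavage of an acetoacetic ester: saponification gives β-keto acid 4, which loses CO2 through its cyclic six-centre transition state, dilute base keeps retro-Claisen cleavage down and the isolated alkene is inert.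

**Step 3**
Reactants: 5 3,7-dimethyloct-6-en-2-one
Product: 6 [(3,7-dimethylocta-2,6-dien-2-yl)oxy]trimethylsilane (E/Z mixture at the enol ether)
Conditions: Me3SiCl, NaI, Et3N, MeCN, rt
Reagents that add atoms: chlorotrimethylsilane, C[Si](C)(C)Cl
Why: Silyl enol ether formation under equilibrating conditions with Me3SiI made in the flask favours the tetrasubstituted C6=C10 enol ether, and a minor terminal isomer would do no harm because its chloride would ionise to the same oxyallyl cation.

**Step 4**
Reactants: 6 [(3,7-dimethylocta-2,6-dien-2-yl)oxy]trimethylsilane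
Product: 7 3-chloro-3,7-dimethyloct-6-en-2-one (racemic)
Conditions: NCS, CH2Cl2, 0 °C; aqueous work-up
Reagents that add atoms: N-chlorosuccinimide, O=C1CCC(=O)N1Cl
Why: Electrophilic α-chlorination of a silyl enol ether: 6 is far more nucleophilic than the trisubstituted side-chain alkene, which SO2Cl2 or Cl2 acting on ketone 5 would attack, so NCS should place chlorine on C10 only and the racemic centre is again of no consequence.

**Step 5**
Reactants: 8 3-methylbut-2-enal
Product: 9 (E)-1-(triisopropylsilyloxy)-3-methylbuta-1,3-diene
Conditions: iPr3SiOTf, Et3N, Et2O, 0 °C to rt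
Reagents that add atoms: triisopropylsilyl trifluoromethanesulfonate, CC(C)[Si](C(C)C)(C(C)C)OS(=O)(=O)C(F)(F)F
Why: Dienol silyl ether formation: O-silylation of the enal followed by removal of a γ-proton by Et3N gives the 1-siloxydiene, and the s-trans form of the O-silylated enal should lead mainly to the E C1=C2 bond that the cycloaddition needs.

**Step 6**
Reactants: 7 3-chloro-3,7-dimethyloct-6-en-2-one; 9 (E)-1-(triisopropylsilyloxy)-3-methylbuta-1,3-diene
Product: 11 2,5-dimethyl-2-(4-methylpent-3-en-1-yl)-3-(triisopropylsilyloxy)cyclohept-4-en-1-one (racemic; both C1 epimers), via oxyallyl cation 10 (not isolated)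
Conditions: LiClO4 (3 M in Et2O), Et3N, 9 (3 equiv), 0 °C to rt
Reagents that add atoms: none
Why: Proposed new method: Et3N, helped by Li+ on the carbonyl oxygen, enolises 7 at its only acidic site C5, LiClO4 pulls the tertiary chloride off C10, and the resulting oxyallyl cation 10 is attacked at its unhindered terminus C5 by the nucleophilic terminus C4 of diene 9 in its s-cis form, after which the enolate carbon C10 bonds to the silyloxy-stabilised cationic C1. The closest known reaction types are the (4+3) cycloadditions of α-halo ketones with furan or cyclopentadiene under Et3N/LiClO4 in Et2O or Et3N in CF3CH2OH and those of 1,1-dialkyl-2-siloxyallyl cations with isoprene, whereas an acyclic 1-siloxydiene has not served as the four-carbon partner. The seven-membered ring C1–C6/C10 closes by this intermolecular (4+3) mode, the second bond being a 7-(enolendo)-exo-trig attack of C10 on C1 that only the E-diene can reach because it alone gives the Z C2=C3 bond. C10 has no controlling element, since its methyl and homoprenyl groups are nearly equal in size and either geometry of 10 can react on either face, so it forms racemic, and C1 follows from the E-diene and the geometry of 10 and is therefore expected as both epimers; C1 is reset in steps 10 and 11 and the C10 enantiomers are parted in step 12. The step needs head-to-tail regioselectivity, secured because the C1 oxygen and the C3 methyl group both polarise 9 towards C4 while C5 is far less hindered than C10, and it needs 9 to outrun the pendant C7 alkene and proton loss from 10, secured by its much higher nucleophilicity and its use in excess. The aprotic salt medium and the bulky iPr3Si group are chosen so that silicon is not stripped from the open intermediate before C10–C1 forms, and closure through the enolate oxygen would give an ionisable silyl acetal that can revert.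

**Step 7**
Reactants: 11 cycloheptenone from step 6
Product: 12 cis-fused 6,8a-dimethyl-3-(prop-1-en-2-yl)-8-(triisopropylsilyloxy)-1,2,3,4,5,8-hexahydroazulen-3a-ol (racemic; C6–OH, C7–isopropenyl and C10–CH3 all β; 6S,7R,10R shown; both C1 epimers)
Conditions: Me2AlCl (2 equiv), CH2Cl2, −78 to 0 °C
Reagents that add atoms: none
Why: Intramolecular carbonyl-ene reaction: C7 of the nucleophilic trisubstituted alkene attacks the aluminium-activated C6 ketone from the ring face that carries the tether, which sets C6–OH cis to C10–CH3 (cis ring fusion), the six-centre transfer of a methyl hydrogen to oxygen requires the isopropenyl group on C7 to lie cis to the new hydroxyl within the forming five-membered ring, and loss of methane from the aluminium complex removes the proton that could ionise the allylic silyl ether.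

**Step 8**
Reactants: 12 isopropenyl alcohol from step 7
Product: 13 cis-fused 3-isopropyl-6,8a-dimethyl-8-(triisopropylsilyloxy)-1,2,3,4,5,8-hexahydroazulen-3a-ol (racemic; 6S,7R,10R shown; both C1 epimers)
Conditions: H2 (1 atm), RhCl(PPh3)3 (5 mol %), toluene/EtOH, rt
Reagents that add atoms: none
Why: Homogeneous hydrogenation with RhCl(PPh3)3 discriminates by alkene substitution, so the 1,1-disubstituted isopropenyl group is saturated while the hindered trisubstituted C2=C3 bond survives, and no stereocentre is formed or touched.

**Step 9**
Reactants: 13 silyl ether from step 8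
Product: 14 3-isopropyl-6,8a-dimethyl-1,2,3,4,5,8-hexahydroazulene-3a,8-diol (racemic; 6S,7R,10R shown; both C1 epimers)
Conditions: Bu4NF, THF, rt to 50 °C
Reagents that add atoms: none
Why: Fluoride-induced cleavage of the silyl ether, driven by the strong Si–F bond and helped by gentle heating at the neopentyl position, leaves the tertiary alcohol and the alkene untouched.

**Step 10**
Reactants: 14 diol mixture from step 9
Product: 15 3a-hydroxy-3-isopropyl-6,8a-dimethyl-2,3,3a,4,5,8a-hexahydroazulen-8(1H)-one (racemic; 6S,7R,10S shown, the C10 descriptor changing only through priorities)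
Conditions: Dess–Martin periodinane, CH2Cl2, 0 °C to rt
Reagents that add atoms: none
Why: Dess–Martin oxidation converts both C1 epimers into one enone, the tertiary C6 hydroxyl cannot be oxidised, and quaternary C10 rules out epimerisation or dehydration of the β-hydroxy ketone.

**Step 11**
Reactants: 15 hydroxy enone from step 10
Product: 16 (1R*,6S*,7R*,10R*)-3-isopropyl-6,8a-dimethyl-1,2,3,4,5,8-hexahydroazulene-3a,8-diol (racemic; C1–OH α; C6–OH β)
Conditions: Me4NBH(OAc)3, MeCN/AcOH, −20 to 0 °C
Reagents that add atoms: none
Why: Evans–Saksena hydroxyl-directed reduction: exchange of one acetate for the β-oriented C6 hydroxyl ties the otherwise unreactive borohydride to the β face, which is also the convex face of the cis-fused bicycle, so hydride reaches C1 from β in a 1,2-sense and the new C1 hydroxyl is α, anti to C6–OH.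

**Step 12**
Reactants: 16 racemic diol; 17 (1S)-(−)-camphanic chloride
Product: 18 (1S)-camphanate of the (1R,6S,7R,10R)-diol at C1–O (single stereoisomer)
Conditions: 17, Et3N, DMAP (cat.), CH2Cl2, rt; separation of the two esters on silica gel, then recrystallisation
Reagents that add atoms: none
Why: Resolution through covalent diastereomers: DMAP-catalysed acylation takes place only at the secondary C1 hydroxyl, the acid chloride has no epimerisable centre so the two esters differ solely in the terpene part and should be separable by chromatography and crystallisation, and an X-ray analysis against the known camphanoyl centres should identify the (1R,6S,7R,10R) ester 18.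

**Step 13**
Reactants: 18 camphanate from step 12
Product: 19 (1R,6S,7R,10R)-3-isopropyl-6,8a-dimethyl-1,2,3,4,5,8-hexahydroazulene-3a,8-diol (single enantiomer)
Conditions: K2CO3, MeOH, 40 °C
Reagents that add atoms: none
Why: Base-catalysed transesterification with methanol breaks the acyl–oxygen bond only, so C1 keeps its configuration and the diol is released as a single enantiomer.

**Step 14**
Reactants: 19 enantiopure diol; 20 4-methoxybenzoyl chloride
Product: 21 (3R,3aS,8R,8aR)-3a-hydroxy-3-isopropyl-6,8a-dimethyl-1,2,3,3a,4,5,8,8a-octahydroazulen-8-yl 4-methoxybenzoate (target; 1R,6S,7R,10R in route numbering)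
Conditions: 20, Et3N, DMAP, CH2Cl2, rt to reflux
Reagents that add atoms: none
Why: DMAP-catalysed acylation reaches only the secondary allylic C1 hydroxyl, the tertiary C6 hydroxyl being inert under these conditions, and the C1–O bond is not broken, so all four stereocentres are retained.

**Compound list**

1 | ethyl 2-methylacetoacetate | CCOC(=O)C(C)C(C)=O | starting material
2 | 5-bromo-2-methylpent-2-ene | CC(C)=CCCBr | starting material
3 | ethyl 2-acetyl-2,6-dimethylhept-5-enoate (racemic) | CCOC(=O)C(C)(CCC=C(C)C)C(C)=O | intermediate
4 | 2-acetyl-2,6-dimethylhept-5-enoic acid (β-keto acid, not isolated) | OC(=O)C(C)(CCC=C(C)C)C(C)=O | intermediate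
5 | 3,7-dimethyloct-6-en-2-one (racemic) | CC(=O)C(C)CCC=C(C)C | intermediate
6 | [(3,7-dimethylocta-2,6-dien-2-yl)oxy]trimethylsilane (E/Z mixture) | CC(O[Si](C)(C)C)=C(C)CCC=C(C)C | intermediate
7 | 3-chloro-3,7-dimethyloct-6-en-2-one (racemic) | CC(=O)C(C)(Cl)CCC=C(C)C | intermediate
8 | 3-methylbut-2-enal | CC(C)=CC=O | starting material
9 | (E)-1-(triisopropylsilyloxy)-3-methylbuta-1,3-diene | C=C(C)/C=C/O[Si](C(C)C)(C(C)C)C(C)C | intermediate
10 | oxyallyl cation C5–C6(O)–C10 bearing methyl and homoprenyl on C10 (not isolated) | C=C([O-])[C+](C)CCC=C(C)C | intermediate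
11 | 2,5-dimethyl-2-(4-methylpent-3-en-1-yl)-3-(triisopropylsilyloxy)cyclohept-4-en-1-one (racemic, 10R shown, both C1 epimers) | O=C1CCC(C)=CC(O[Si](C(C)C)(C(C)C)C(C)C)[C@@]1(C)CCC=C(C)C | intermediate
12 | cis-fused isopropenyl carbinol, C1–OSi(iPr)3 (racemic, 6S,7R,10R shown, both C1 epimers) | CC(C)[Si](C(C)C)(C(C)C)OC1C=C(C)CC[C@]2(O)[C@@H](C(C)=C)CC[C@]12C | intermediate
13 | cis-fused isopropyl carbinol, C1–OSi(iPr)3 (racemic, 6S,7R,10R shown, both C1 epimers) | CC(C)[Si](C(C)C)(C(C)C)OC1C=C(C)CC[C@]2(O)[C@@H](C(C)C)CC[C@]12C | intermediate
14 | C1,C6-diol (racemic, 6S,7R,10R shown, both C1 epimers) | OC1C=C(C)CC[C@]2(O)[C@@H](C(C)C)CC[C@]12C | intermediate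
15 | C6-hydroxy C1-enone (racemic, 6S,7R,10S shown) | O=C1C=C(C)CC[C@]2(O)[C@@H](C(C)C)CC[C@]12C | intermediate
16 | C1α,C6β-diol (racemic, 1R,6S,7R,10R shown) | O[C@@H]1C=C(C)CC[C@]2(O)[C@@H](C(C)C)CC[C@]12C | intermediate
17 | (1S,4R)-4,7,7-trimethyl-3-oxo-2-oxabicyclo[2.2.1]heptane-1-carbonyl chloride, (1S)-(−)-camphanic chloride | CC1(C)[C@@]2(C)CC[C@@]1(OC2=O)C(Cl)=O | starting material
18 | (1S)-camphanate of the (1R,6S,7R,10R)-diol | CC1(C)[C@@]2(C)CC[C@@]1(OC2=O)C(=O)O[C@@H]3C=C(C)CC[C@]4(O)[C@@H](C(C)C)CC[C@]34C | intermediate
19 | (1R,6S,7R,10R)-diol (single enantiomer) | O[C@@H]1C=C(C)CC[C@]2(O)[C@@H](C(C)C)CC[C@]12C | intermediate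
20 | 4-methoxybenzoyl chloride | COc1ccc(cc1)C(Cl)=O | starting material
21 | CNP0158828.3 | COc1ccc(C(=O)O[C@@H]2C=C(C)CC[C@]3(O)[C@@H](C(C)C)CC[C@]23C)cc1 | target

**Totals.** Total step count: 14. Longest linear sequence: 13 steps (steps 1–4 and 6–14).

**Steps most likely to fail**

1. Step 6.
   - Risk: silicon may be lost from the open-chain intermediate before the second bond forms. The enolate may close through oxygen or at C3. The cation may also be consumed by its own C7 alkene or by proton loss.
   - Fallback: this uses known chemistry only, with no cycloaddition. It sets out from 3 and comes back at 11.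
   - Prop-2-yn-1-ol is carbometallated with MeMgBr/CuI and quenched with I2 to give (Z)-3-iodo-2-methylprop-2-en-1-ol F1. PBr3 converts this into (Z)-3-bromo-1-iodo-2-methylprop-1-ene F2.
   - The kinetic enolate of 3 (LiN(iPr)2, THF, −78 °C) can only form at the acetyl methyl group C5. It is alkylated with F2 to give the iodoalkenyl keto ester F3, which holds all of C1–C10.
   - iBu2AlH reduces ester and ketone to the diol F4, and Dess–Martin oxidation gives the keto aldehyde F5.
   - An intramolecular Nozaki–Hiyama–Kishi reaction (CrCl2, NiCl2 cat., DMF, high dilution) joins C2 to C1, chemoselectively at the aldehyde and with retention of the Z alkene. This gives the hydroxy cycloheptenone F6.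
   - iPr3SiOTf/2,6-lutidine then gives 11 as the same racemic epimer mixture.

2. Step 7.
   - Risk: the Lewis acid may ionise the allylic C1–O bond, or the hindered C6 ketone may not react.
   - Fallback: it sets out from 11 and comes back at 12.
   - Ene-type allylic chlorination of the electron-rich, unhindered side-chain alkene (NaOCl, CeCl3·7H2O, CH2Cl2/H2O, 0 °C) gives the secondary allylic chloride F7.
   - SmI2 (THF, 0 °C) converts F7 into an allylsamarium species. This adds to C6 through its C7 terminus in an intramolecular Barbier reaction.
   - The metal bridges the carbonyl oxygen and the allyl terminus, so hydroxyl and isopropenyl should again end up cis. No strong Lewis acid is present.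

3. Step 12.
   - Risk: the two camphanates may differ too little in chromatographic and crystallisation behaviour to be parted.
   - Fallback: it sets out from 16 and comes back at 21.
   - Racemic 16 is acylated with 20 under the conditions of step 14. This gives 21 together with the mirror image of the target F8.
   - The pair is separated by preparative chromatography on an amylose tris(3,5-dimethylphenylcarbamate) phase, where the anisoate offers a π-binding handle.
   - The absolute configuration is then assigned by correlation with a small sample of 18.

**Further compounds**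

F1 | step 6 | (Z)-3-iodo-2-methylprop-2-en-1-ol | OC/C(C)=C\I
F2 | step 6 | (Z)-3-bromo-1-iodo-2-methylprop-1-ene | BrC/C(C)=C\I
F3 | step 6 | ethyl 2-[(Z)-5-iodo-4-methylpent-4-enoyl]-2,6-dimethylhept-5-enoate (racemic) | CCOC(=O)C(C)(CCC=C(C)C)C(=O)CC/C(C)=C\I
F4 | step 6 | (Z)-2-(1-hydroxy-5-iodo-4-methylpent-4-enyl)-2,6-dimethylhept-5-en-1-ol (diastereomer mixture) | OCC(C)(CCC=C(C)C)C(O)CC/C(C)=C\I
F5 | step 6 | 2-[(Z)-5-iodo-4-methylpent-4-enoyl]-2,6-dimethylhept-5-enal (racemic) | O=CC(C)(CCC=C(C)C)C(=O)CC/C(C)=C\I
F6 | step 6 | 3-hydroxy-2,5-dimethyl-2-(4-methylpent-3-en-1-yl)cyclohept-4-en-1-one (racemic, 10R shown, both C1 epimers) | O=C1CCC(C)=CC(O)[C@@]1(C)CCC=C(C)C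
F7 | step 7 | 2-(3-chloro-4-methylpent-4-en-1-yl)-2,5-dimethyl-3-(triisopropylsilyloxy)cyclohept-4-en-1-one (racemic, epimer mixture) | O=C1CCC(C)=CC(O[Si](C(C)C)(C(C)C)C(C)C)[C@@]1(C)CCC(Cl)C(C)=C
F8 | step 12 | mirror image of the target, (1S,6R,7S,10S) | COc1ccc(C(=O)O[C@H]2C=C(C)CC[C@@]3(O)[C@H](C(C)C)CC[C@@]23C)cc1
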